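Ring B of the target is a cyclohexene (C6=C7) whose four stereocentres C5, C8, C9 and C10 all sit on the two σ-bonds C5–C10 and C8–C9, while C1–C4 of ring A can serve as a tether. Both rings are therefore traced back to one acyclic triene. A Lewis-acid-promoted intramolecular Diels–Alder reaction of an (E)-3-methylenoyl oxazolidinone (C9=C10) with an (E,Z)-diene (C5–C8) closes rings A and B, forms both bonds and sets all four centres from a single benzyl-bearing auxiliary. The precursor is the (R)-4-benzyloxazolidinone imide of (2E,8E,10Z)-3,7,7-trimethyl-12-silyloxydodeca-2,8,10-trienoic acid. The C12–C16 unit is attached afterwards by B-alkyl Suzuki coupling.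

Key step: step 9

Remark: labdane numbering is used (C1–C10 decalin, C11–C16 side chain, C17 on C8, C20 on C10); C17–O is carried as a triisopropylsilyl ether, whose hindered oxygen should resist Me2AlCl and two saponifications better than a smaller silyl ether.

Step 1
Reactants: 1 prop-2-yn-1-ol
Product: 2 triisopropyl(prop-2-yn-1-yloxy)silane
Conditions: i-Pr3SiCl, imidazole, CH2Cl2, 0 °C to rt
Reagents that add atoms: chlorotri(propan-2-yl)silane, CC(C)[Si](Cl)(C(C)C)C(C)C
Why: Imidazole-promoted O-silylation of a primary alcohol is routine and installs the bulky silyl ether that is kept until step 17.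

Step 2
Reactants: 3 ethyl 3-oxobutanoate
Product: 4 ethyl (2E)-3-{[(trifluoromethyl)sulfonyl]oxy}but-2-enoate
Conditions: Tf2O, aq. Me4NOH, toluene, 0–5 °C
Reagents that add atoms: trifluoromethanesulfonic anhydride, O=S(=O)(OS(=O)(=O)C(F)(F)F)C(F)(F)F
Why: Enol triflation of a β-keto ester through its non-chelated tetramethylammonium enolate should place the triflate trans to the ester (E), whereas lithium-chelated enolates give the Z isomer.

Step 3
Reactants: 5 2,2-dimethylpent-4-enal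
Product: 6 (1E)-1-iodo-3,3-dimethylhexa-1,5-diene
Conditions: CrCl2, CHI3, THF, 0 °C to rt
Reagents that add atoms: iodoform, IC(I)I
Why: Takai iodo-olefination converts the hindered, non-enolisable aldehyde into the vinyl iodide, and the E geometry is the normal outcome of this chromium-mediated reaction, reinforced here by the quaternary substituent.

Step 4
Reactants: 6 (1E)-1-iodo-3,3-dimethylhexa-1,5-diene; 2 triisopropyl(prop-2-yn-1-yloxy)silane
Product: 7 {[(4E)-6,6-dimethylnona-4,8-dien-2-yn-1-yl]oxy}triisopropylsilane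
Conditions: PdCl2(PPh3)2, CuI, Et3N, THF, rt
Reagents that add atoms: none
Why: Sonogashira coupling of a vinyl iodide with a terminal alkyne proceeds at room temperature with retention of the E geometry and leaves the isolated terminal alkene untouched.

Step 5
Reactants: 7 {[(4E)-6,6-dimethylnona-4,8-dien-2-yn-1-yl]oxy}triisopropylsilane; 4 ethyl (2E)-3-{[(trifluoromethyl)sulfonyl]oxy}but-2-enoate
Product: 9 ethyl (2E,8E)-3,7,7-trimethyl-12-[(triisopropylsilyl)oxy]dodeca-2,8-dien-10-ynoate, via B-alkyl-9-borabicyclononane 8 (not isolated)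
Conditions: 9-BBN (1.05 equiv), THF, 0 °C to rt; then 4, PdCl2(dppf), aq. K3PO4, DMF, rt to 50 °C
Reagents that add atoms: none
Why: 9-BBN hydroborates the monosubstituted alkene anti-Markovnikov far faster than the internal conjugated alkyne, and the B-alkyl Suzuki–Miyaura coupling of 8 with the activated enol triflate occurs with retention, so C10 receives C1 trans to the ester (2E).

Step 6
Reactants: 9 ethyl (2E,8E)-3,7,7-trimethyl-12-[(triisopropylsilyl)oxy]dodeca-2,8-dien-10-ynoate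
Product: 10 ethyl (2E,8E,10Z)-3,7,7-trimethyl-12-[(triisopropylsilyl)oxy]dodeca-2,8,10-trienoate
Conditions: Zn dust activated with Cu(OAc)2 and AgNO3, MeOH/H2O/i-PrOH, 40 °C
Reagents that add atoms: none
Why: Reduction of a conjugated alkyne with copper/silver-activated zinc (Boland reduction) delivers both hydrogens cis and stops at the alkene, giving the 10Z diene without touching the enoate or the E alkene.

Step 7
Reactants: 10 ethyl (2E,8E,10Z)-3,7,7-trimethyl-12-[(triisopropylsilyl)oxy]dodeca-2,8,10-trienoate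
Product: 11 (2E,8E,10Z)-3,7,7-trimethyl-12-[(triisopropylsilyl)oxy]dodeca-2,8,10-trienoic acid
Conditions: LiOH, THF/MeOH/H2O, 45 °C; then 1 M HCl, 0 °C
Reagents that add atoms: lithium hydroxide, [Li+].[OH-]
Why: Saponification of the ethyl ester with aqueous hydroxide leaves the triisopropylsilyl ether and the three alkene geometries unchanged.

Step 8
Reactants: 11 (2E,8E,10Z)-3,7,7-trimethyl-12-[(triisopropylsilyl)oxy]dodeca-2,8,10-trienoic acid; 12 (4R)-4-benzyl-1,3-oxazolidin-2-one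
Product: 14 (4R)-4-benzyl-3-{(2E,8E,10Z)-3,7,7-trimethyl-12-[(triisopropylsilyl)oxy]dodeca-2,8,10-trienoyl}-1,3-oxazolidin-2-one, via mixed pivalic anhydride 13 (not isolated)
Conditions: t-BuCOCl, Et3N, THF, −20 °C; then LiCl, 12, rt
Reagents that add atoms: none
Why: N-Acylation of the oxazolidinone by a mixed pivalic anhydride under LiCl/Et3N activation occurs at the less hindered enoyl carbonyl and needs no strong base, so the 2E geometry is kept.

Step 9
Reactants: 14 (4R)-4-benzyl-3-{(2E,8E,10Z)-3,7,7-trimethyl-12-[(triisopropylsilyl)oxy]dodeca-2,8,10-trienoyl}-1,3-oxazolidin-2-one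
Product: 15 (4R)-4-benzyl-3-{[(1R,2S,4aR,8aR)-5,5,8a-trimethyl-2-{[(triisopropylsilyl)oxy]methyl}-1,2,4a,5,6,7,8,8a-octahydronaphthalen-1-yl]carbonyl}-1,3-oxazolidin-2-one
Conditions: Me2AlCl (1.6 equiv), CH2Cl2, −30 to 0 °C; 1 M HCl quench
Reagents that add atoms: none
Why: Two equivalents of Me2AlCl convert the imide into a cationic dimethylaluminium chelate that holds the enoyl unit s-cis and coplanar with the auxiliary and lowers its LUMO, so that a concerted, suprafacial, asynchronous [4+2] cycloaddition of C9=C10 onto C5=C6–C7=C8 can run below 0 °C, where neither 1,5-hydrogen shift from C17 nor Z to E drift of the diene competes; the closest known reaction type is the aluminium-promoted type 1 intramolecular Diels–Alder reaction of 2,8,10-trienoyl oxazolidinones to trans-fused octalins. Ring B closes as the new cyclohexene of the cycloaddition (bonds C5–C10 and C8–C9, alkene C6=C7), and ring A closes in the same event as the six-membered ring that the C1–C4 tether spans between C10 and C5, trans-fused because the carbonyl-endo transition state places the tether exo with a chair-like C1–C4 chain. C9 and C10 take their absolute configuration from the benzyl group of 12, which blocks one face of the planar chelate so that the diene adds to the C9-Re face, and their cis relation (C11 with C20) follows from the 2E geometry. C5 is fixed relative to C10 by the endo topology and the 8E geometry (H-5 anti to C20). C8 is fixed by the 10Z geometry, which places C17 inside the diene and therefore trans to the endo C11 carbonyl. The step thus needs face and endo selectivity: the chelated auxiliary supplies the first, and the second is reinforced because an exo carbonyl would clash with the inward-pointing CH2O group at C8.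

Step 10
Reactants: 15 (4R)-4-benzyl-3-{[(1R,2S,4aR,8aR)-5,5,8a-trimethyl-2-{[(triisopropylsilyl)oxy]methyl}-1,2,4a,5,6,7,8,8a-octahydronaphthalen-1-yl]carbonyl}-1,3-oxazolidin-2-one
Product: 16 [(1R,2S,4aR,8aR)-5,5,8a-trimethyl-2-{[(triisopropylsilyl)oxy]methyl}-1,2,4a,5,6,7,8,8a-octahydronaphthalen-1-yl]methanol
Conditions: LiBH4, MeOH (1 equiv), THF, 0 °C
Reagents that add atoms: none
Why: Reductive cleavage of an N-acyloxazolidinone with LiBH4 attacks the exocyclic carbonyl and releases the auxiliary and the C11 primary alcohol without touching C9.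

Step 11
Reactants: 16 [(1R,2S,4aR,8aR)-5,5,8a-trimethyl-2-{[(triisopropylsilyl)oxy]methyl}-1,2,4a,5,6,7,8,8a-octahydronaphthalen-1-yl]methanol
Product: 17 (1R,2S,4aR,8aR)-5,5,8a-trimethyl-2-{[(triisopropylsilyl)oxy]methyl}-1,2,4a,5,6,7,8,8a-octahydronaphthalene-1-carbaldehyde
Conditions: Dess–Martin periodinane, CH2Cl2, 0 °C to rt
Reagents that add atoms: none
Why: Dess–Martin oxidation converts the neopentyl-type primary alcohol into the aldehyde under mild conditions that should not epimerise C9, whose equatorial substituent is in any case the stable arrangement.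

Step 12
Reactants: 17 (1R,2S,4aR,8aR)-5,5,8a-trimethyl-2-{[(triisopropylsilyl)oxy]methyl}-1,2,4a,5,6,7,8,8a-octahydronaphthalene-1-carbaldehyde
Product: 18 {[(1R,2S,4aR,8aS)-1-ethenyl-5,5,8a-trimethyl-1,2,4a,5,6,7,8,8a-octahydronaphthalen-2-yl]methoxy}triisopropylsilane
Conditions: Ph3PCH3Br, KOtBu, THF, 0 °C to rt
Reagents that add atoms: methyltriphenylphosphonium bromide, C[P+](c1ccccc1)(c1ccccc1)c1ccccc1.[Br-]
Why: Wittig methylenation with the non-stabilised ylide is fast even for hindered aldehydes and installs C12 (the C10 descriptor changes only because the CIP priorities change).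

Step 13
Reactants: 19 methyl 4-hydroxybut-2-ynoate
Product: 20 methyl (2Z)-4-hydroxy-3-iodobut-2-enoate
Conditions: LiI, AcOH (2 equiv), MeCN, 70 °C
Reagents that add atoms: lithium iodide, [Li+].[I-]
Why: Hydroiodination of a 2-ynoate with iodide and acetic acid is an anti addition (iodide at C3, protonation from the opposite side), which places iodine cis to the ester (Z) and the hydroxymethyl group trans to it, so no lactone can form.

Step 14
Reactants: 18 {[(1R,2S,4aR,8aS)-1-ethenyl-5,5,8a-trimethyl-1,2,4a,5,6,7,8,8a-octahydronaphthalen-2-yl]methoxy}triisopropylsilane; 20 methyl (2Z)-4-hydroxy-3-iodobut-2-enoate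
Product: 22 methyl (2E)-4-hydroxy-3-{2-[(1R,2S,4aR,8aS)-5,5,8a-trimethyl-2-{[(triisopropylsilyl)oxy]methyl}-1,2,4a,5,6,7,8,8a-octahydronaphthalen-1-yl]ethyl}but-2-enoate, via alkylborane 21 (not isolated)
Conditions: 9-BBN, THF, rt to 45 °C; then aq. Cs2CO3, 20, PdCl2(dppf), AsPh3, DMF, rt
Reagents that add atoms: none
Why: 9-BBN adds to the terminal vinyl group (boron at C12) much faster than to the ring C6=C7 alkene, and B-alkyl Suzuki–Miyaura coupling with the β-iodo enoate forms C12–C13 with retention, giving the 13E geometry of the target.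

Step 15
Reactants: 22 methyl (2E)-4-hydroxy-3-{2-[(1R,2S,4aR,8aS)-5,5,8a-trimethyl-2-{[(triisopropylsilyl)oxy]methyl}-1,2,4a,5,6,7,8,8a-octahydronaphthalen-1-yl]ethyl}but-2-enoate
Product: 23 (2E)-4-hydroxy-3-{2-[(1R,2S,4aR,8aS)-5,5,8a-trimethyl-2-{[(triisopropylsilyl)oxy]methyl}-1,2,4a,5,6,7,8,8a-octahydronaphthalen-1-yl]ethyl}but-2-enoic acid
Conditions: LiOH, THF/H2O, rt to 40 °C; then 1 M HCl, 0 °C
Reagents that add atoms: lithium hydroxide, [Li+].[OH-]
Why: Saponification of the methyl ester is done while C17 is still a silyl ether, so no epimerisable or conjugation-prone carbonyl is yet present at C8.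

Step 16
Reactants: 23 (2E)-4-hydroxy-3-{2-[(1R,2S,4aR,8aS)-5,5,8a-trimethyl-2-{[(triisopropylsilyl)oxy]methyl}-1,2,4a,5,6,7,8,8a-octahydronaphthalen-1-yl]ethyl}but-2-enoic acid
Product: 25 (2E)-4-(acetyloxy)-3-{2-[(1R,2S,4aR,8aS)-5,5,8a-trimethyl-2-{[(triisopropylsilyl)oxy]methyl}-1,2,4a,5,6,7,8,8a-octahydronaphthalen-1-yl]ethyl}but-2-enoic acid, via mixed acetic anhydride 24 (not isolated)
Conditions: Ac2O, pyridine, DMAP (cat.), CH2Cl2, 0 °C to rt; then H2O/pyridine, rt
Reagents that add atoms: acetic anhydride, CC(=O)OC(C)=O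
Why: Pyridine/DMAP acetylation esterifies the primary allylic alcohol, and the mixed anhydride formed at the carboxyl group is hydrolysed back to the acid on aqueous work-up.

Step 17
Reactants: 25 (2E)-4-(acetyloxy)-3-{2-[(1R,2S,4aR,8aS)-5,5,8a-trimethyl-2-{[(triisopropylsilyl)oxy]methyl}-1,2,4a,5,6,7,8,8a-octahydronaphthalen-1-yl]ethyl}but-2-enoic acid
Product: 26 (2E)-4-(acetyloxy)-3-{2-[(1R,2S,4aR,8aS)-2-(hydroxymethyl)-5,5,8a-trimethyl-1,2,4a,5,6,7,8,8a-octahydronaphthalen-1-yl]ethyl}but-2-enoic acid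
Conditions: HF·pyridine, pyridine, THF, 0 °C to rt
Reagents that add atoms: none
Why: Fluoride-mediated desilylation with buffered HF·pyridine cleaves the Si–O bond without touching the acetate, the enoic acid or the alkenes.

Step 18
Reactants: 26 (2E)-4-(acetyloxy)-3-{2-[(1R,2S,4aR,8aS)-2-(hydroxymethyl)-5,5,8a-trimethyl-1,2,4a,5,6,7,8,8a-octahydronaphthalen-1-yl]ethyl}but-2-enoic acid
Product: 28 (1R,2S,4aR,8aS)-1-[(3E)-3-(acetoxymethyl)-4-carboxybut-3-en-1-yl]-5,5,8a-trimethyl-1,2,4a,5,6,7,8,8a-octahydronaphthalene-2-carboxylic acid, via aldehyde 27 (not isolated)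
Conditions: TEMPO (cat.), PhI(OAc)2, MeCN/pH 7 phosphate buffer, rt
Reagents that add atoms: water, O
Why: Oxoammonium (TEMPO/PhI(OAc)2) oxidation in aqueous acetonitrile takes the primary alcohol through the aldehyde hydrate to the acid under near-neutral conditions, so the β,γ-unsaturated C8 centre (already in its more stable pseudo-equatorial configuration) should be neither epimerised nor conjugated, and the acetate survives.

Compound list
1 | prop-2-yn-1-ol | C#CCO | starting material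
2 | triisopropyl(prop-2-yn-1-yloxy)silane | C#CCO[Si](C(C)C)(C(C)C)C(C)C | intermediate
3 | ethyl 3-oxobutanoate | CCOC(=O)CC(C)=O | starting material
4 | ethyl (2E)-3-{[(trifluoromethyl)sulfonyl]oxy}but-2-enoate | CCOC(=O)/C=C(C)/OS(=O)(=O)C(F)(F)F | intermediate
5 | 2,2-dimethylpent-4-enal | C=CCC(C)(C)C=O | starting material
6 | (1E)-1-iodo-3,3-dimethylhexa-1,5-diene | C=CCC(C)(C)/C=C/I | intermediate
7 | {[(4E)-6,6-dimethylnona-4,8-dien-2-yn-1-yl]oxy}triisopropylsilane | C=CCC(C)(C)/C=C/C#CCO[Si](C(C)C)(C(C)C)C(C)C | intermediate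
8 | 9-{(5E)-4,4-dimethyl-9-[(triisopropylsilyl)oxy]non-5-en-7-yn-1-yl}-9-borabicyclo[3.3.1]nonane | C1CC2CCCC(C1)B2CCCC(C)(C)/C=C/C#CCO[Si](C(C)C)(C(C)C)C(C)C | intermediate
9 | ethyl (2E,8E)-3,7,7-trimethyl-12-[(triisopropylsilyl)oxy]dodeca-2,8-dien-10-ynoate | CCOC(=O)/C=C(C)/CCCC(C)(C)/C=C/C#CCO[Si](C(C)C)(C(C)C)C(C)C | intermediate
10 | ethyl (2E,8E,10Z)-3,7,7-trimethyl-12-[(triisopropylsilyl)oxy]dodeca-2,8,10-trienoate | CCOC(=O)/C=C(C)/CCCC(C)(C)/C=C/C=C\CO[Si](C(C)C)(C(C)C)C(C)C | intermediate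
11 | (2E,8E,10Z)-3,7,7-trimethyl-12-[(triisopropylsilyl)oxy]dodeca-2,8,10-trienoic acid | OC(=O)/C=C(C)/CCCC(C)(C)/C=C/C=C\CO[Si](C(C)C)(C(C)C)C(C)C | intermediate
12 | (4R)-4-benzyl-1,3-oxazolidin-2-one | O=C1N[C@H](Cc2ccccc2)CO1 | starting material
13 | 2,2-dimethylpropanoic (2E,8E,10Z)-3,7,7-trimethyl-12-[(triisopropylsilyl)oxy]dodeca-2,8,10-trienoic anhydride | CC(C)(C)C(=O)OC(=O)/C=C(C)/CCCC(C)(C)/C=C/C=C\CO[Si](C(C)C)(C(C)C)C(C)C | intermediate
14 | (4R)-4-benzyl-3-{(2E,8E,10Z)-3,7,7-trimethyl-12-[(triisopropylsilyl)oxy]dodeca-2,8,10-trienoyl}-1,3-oxazolidin-2-one | O=C(/C=C(C)/CCCC(C)(C)/C=C/C=C\CO[Si](C(C)C)(C(C)C)C(C)C)N1[C@H](Cc2ccccc2)COC1=O | intermediate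
15 | (4R)-4-benzyl-3-{[(1R,2S,4aR,8aR)-5,5,8a-trimethyl-2-{[(triisopropylsilyl)oxy]methyl}-1,2,4a,5,6,7,8,8a-octahydronaphthalen-1-yl]carbonyl}-1,3-oxazolidin-2-one | O=C([C@@H]1[C@@H](CO[Si](C(C)C)(C(C)C)C(C)C)C=C[C@@H]2C(C)(C)CCC[C@@]12C)N3[C@H](Cc4ccccc4)COC3=O | intermediate
16 | [(1R,2S,4aR,8aR)-5,5,8a-trimethyl-2-{[(triisopropylsilyl)oxy]methyl}-1,2,4a,5,6,7,8,8a-octahydronaphthalen-1-yl]methanol | OC[C@@H]1[C@@H](CO[Si](C(C)C)(C(C)C)C(C)C)C=C[C@@H]2C(C)(C)CCC[C@@]12C | intermediate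
17 | (1R,2S,4aR,8aR)-5,5,8a-trimethyl-2-{[(triisopropylsilyl)oxy]methyl}-1,2,4a,5,6,7,8,8a-octahydronaphthalene-1-carbaldehyde | O=C[C@@H]1[C@@H](CO[Si](C(C)C)(C(C)C)C(C)C)C=C[C@@H]2C(C)(C)CCC[C@@]12C | intermediate
18 | {[(1R,2S,4aR,8aS)-1-ethenyl-5,5,8a-trimethyl-1,2,4a,5,6,7,8,8a-octahydronaphthalen-2-yl]methoxy}triisopropylsilane | C=C[C@@H]1[C@@H](CO[Si](C(C)C)(C(C)C)C(C)C)C=C[C@@H]2C(C)(C)CCC[C@@]12C | intermediate
19 | methyl 4-hydroxybut-2-ynoate | COC(=O)C#CCO | starting material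
20 | methyl (2Z)-4-hydroxy-3-iodobut-2-enoate | COC(=O)/C=C(\I)CO | intermediate
21 | 9-{2-[(1R,2S,4aR,8aS)-5,5,8a-trimethyl-2-{[(triisopropylsilyl)oxy]methyl}-1,2,4a,5,6,7,8,8a-octahydronaphthalen-1-yl]ethyl}-9-borabicyclo[3.3.1]nonane | C1CC2CCCC(C1)B2CC[C@@H]3[C@@H](CO[Si](C(C)C)(C(C)C)C(C)C)C=C[C@@H]4C(C)(C)CCC[C@@]34C | intermediate
22 | methyl (2E)-4-hydroxy-3-{2-[(1R,2S,4aR,8aS)-5,5,8a-trimethyl-2-{[(triisopropylsilyl)oxy]methyl}-1,2,4a,5,6,7,8,8a-octahydronaphthalen-1-yl]ethyl}but-2-enoate | COC(=O)/C=C(/CO)CC[C@@H]1[C@@H](CO[Si](C(C)C)(C(C)C)C(C)C)C=C[C@@H]2C(C)(C)CCC[C@@]12C | intermediate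
23 | (2E)-4-hydroxy-3-{2-[(1R,2S,4aR,8aS)-5,5,8a-trimethyl-2-{[(triisopropylsilyl)oxy]methyl}-1,2,4a,5,6,7,8,8a-octahydronaphthalen-1-yl]ethyl}but-2-enoic acid | OC(=O)/C=C(/CO)CC[C@@H]1[C@@H](CO[Si](C(C)C)(C(C)C)C(C)C)C=C[C@@H]2C(C)(C)CCC[C@@]12C | intermediate
24 | acetic (2E)-4-(acetyloxy)-3-{2-[(1R,2S,4aR,8aS)-5,5,8a-trimethyl-2-{[(triisopropylsilyl)oxy]methyl}-1,2,4a,5,6,7,8,8a-octahydronaphthalen-1-yl]ethyl}but-2-enoic anhydride | CC(=O)OC(=O)/C=C(/COC(C)=O)CC[C@@H]1[C@@H](CO[Si](C(C)C)(C(C)C)C(C)C)C=C[C@@H]2C(C)(C)CCC[C@@]12C | intermediate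
25 | (2E)-4-(acetyloxy)-3-{2-[(1R,2S,4aR,8aS)-5,5,8a-trimethyl-2-{[(triisopropylsilyl)oxy]methyl}-1,2,4a,5,6,7,8,8a-octahydronaphthalen-1-yl]ethyl}but-2-enoic acid | CC(=O)OC/C(=C/C(=O)O)CC[C@@H]1[C@@H](CO[Si](C(C)C)(C(C)C)C(C)C)C=C[C@@H]2C(C)(C)CCC[C@@]12C | intermediate
26 | (2E)-4-(acetyloxy)-3-{2-[(1R,2S,4aR,8aS)-2-(hydroxymethyl)-5,5,8a-trimethyl-1,2,4a,5,6,7,8,8a-octahydronaphthalen-1-yl]ethyl}but-2-enoic acid | CC(=O)OC/C(=C/C(=O)O)CC[C@@H]1[C@@H](CO)C=C[C@@H]2C(C)(C)CCC[C@@]12C | intermediate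
27 | (2E)-4-(acetyloxy)-3-{2-[(1R,2S,4aR,8aS)-2-formyl-5,5,8a-trimethyl-1,2,4a,5,6,7,8,8a-octahydronaphthalen-1-yl]ethyl}but-2-enoic acid | CC(=O)OC/C(=C/C(=O)O)CC[C@@H]1[C@@H](C=O)C=C[C@@H]2C(C)(C)CCC[C@@]12C | intermediate
28 | (1R,2S,4aR,8aS)-1-[(3E)-3-(acetoxymethyl)-4-carboxybut-3-en-1-yl]-5,5,8a-trimethyl-1,2,4a,5,6,7,8,8a-octahydronaphthalene-2-carboxylic acid (labdane numbering 5R,8S,9R,10S,13E) | CC(=O)OC/C(=C/C(=O)O)CC[C@@H]1[C@@H](C(=O)O)C=C[C@@H]2C(C)(C)CCC[C@@]12C | target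

Total step count: 18.
Longest linear sequence: 15 steps (steps 3–12 and 14–18, from aldehyde 5).

Steps most likely to fail

Step 9. The β,β-disubstituted enoyl unit may twist out of the chelate plane or react too slowly with the Z-substituted diene. Facial discrimination by the benzyl group would then be eroded, or the stoichiometric aluminium acid would attack the dienyl ether before cycloaddition. Stereocontrol would then be moved from the auxiliary to a catalyst. Acid 11 would be converted via mixed anhydride 13 into the achiral imide 3-{(2E,8E,10Z)-3,7,7-trimethyl-12-[(triisopropylsilyl)oxy]dodeca-2,8,10-trienoyl}-1,3-oxazolidin-2-one F1. F1 would be cyclised with a catalytic amount of [Cu((S,S)-t-Bu-box)](SbF6)2, the cationic bis(oxazoline) complex of divalent copper, in CH2Cl2 at room temperature. The (S,S) ligand is the one expected to expose the same C9-Re face in the square-planar two-point chelate. This should give 3-{[(1R,2S,4aR,8aR)-5,5,8a-trimethyl-2-{[(triisopropylsilyl)oxy]methyl}-1,2,4a,5,6,7,8,8a-octahydronaphthalen-1-yl]carbonyl}-1,3-oxazolidin-2-one F2. LiBH4 reduction of F2 under the conditions of step 10 comes back to the route at alcohol 16.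

Step 10. The exocyclic carbonyl is flanked by quaternary C10 and by C8, so hydride may instead attack the ring carbamate carbonyl and open the oxazolidinone. In that case 15 would be hydrolysed with LiOH/H2O2 (THF/H2O, 0 °C), since the hydroperoxide anion selects the exocyclic carbonyl even in hindered imides. This should give (1R,2S,4aR,8aR)-5,5,8a-trimethyl-2-{[(triisopropylsilyl)oxy]methyl}-1,2,4a,5,6,7,8,8a-octahydronaphthalene-1-carboxylic acid F3 and recovered 12. LiAlH4 (THF, 0 °C) would then reduce F3 to alcohol 16, where the route is rejoined.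

Step 5. Hydroboration may not stay confined to the terminal alkene (addition to the conjugated enyne), or the alkyne may interfere in the palladium step. The enyne would then be kept out of this step by changing the order of events, starting from aldehyde 5. Acetalisation (HC(OMe)3, TsOH cat., MeOH) should give 5,5-dimethoxy-4,4-dimethylpent-1-ene F4. 9-BBN should convert F4 into 9-(5,5-dimethoxy-4,4-dimethylpentyl)-9-borabicyclo[3.3.1]nonane F5 (not isolated), which would be coupled with triflate 4 as in step 5 to give ethyl (2E)-8,8-dimethoxy-3,7,7-trimethyloct-2-enoate F6. Mild aqueous acid (TsOH, acetone/H2O) should free ethyl (2E)-3,7,7-trimethyl-8-oxooct-2-enoate F7. Takai iodo-olefination (CrCl2, CHI3, THF) should give ethyl (2E,8E)-9-iodo-3,7,7-trimethylnona-2,8-dienoate F8. Sonogashira coupling of F8 with alkyne 2 (PdCl2(PPh3)2, CuI, Et3N) comes back to the route at enynoate 9.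

Further compounds
F1 | step 9 | 3-{(2E,8E,10Z)-3,7,7-trimethyl-12-[(triisopropylsilyl)oxy]dodeca-2,8,10-trienoyl}-1,3-oxazolidin-2-one | O=C(/C=C(C)/CCCC(C)(C)/C=C/C=C\CO[Si](C(C)C)(C(C)C)C(C)C)N1CCOC1=O
F2 | step 9 | 3-{[(1R,2S,4aR,8aR)-5,5,8a-trimethyl-2-{[(triisopropylsilyl)oxy]methyl}-1,2,4a,5,6,7,8,8a-octahydronaphthalen-1-yl]carbonyl}-1,3-oxazolidin-2-one | O=C([C@@H]1[C@@H](CO[Si](C(C)C)(C(C)C)C(C)C)C=C[C@@H]2C(C)(C)CCC[C@@]12C)N3CCOC3=O
F3 | step 10 | (1R,2S,4aR,8aR)-5,5,8a-trimethyl-2-{[(triisopropylsilyl)oxy]methyl}-1,2,4a,5,6,7,8,8a-octahydronaphthalene-1-carboxylic acid | OC(=O)[C@@H]1[C@@H](CO[Si](C(C)C)(C(C)C)C(C)C)C=C[C@@H]2C(C)(C)CCC[C@@]12C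
F4 | step 5 | 5,5-dimethoxy-4,4-dimethylpent-1-ene | C=CCC(C)(C)C(OC)OC
F5 | step 5 | 9-(5,5-dimethoxy-4,4-dimethylpentyl)-9-borabicyclo[3.3.1]nonane | C1CC2CCCC(C1)B2CCCC(C)(C)C(OC)OC
F6 | step 5 | ethyl (2E)-8,8-dimethoxy-3,7,7-trimethyloct-2-enoate | CCOC(=O)/C=C(C)/CCCC(C)(C)C(OC)OC
F7 | step 5 | ethyl (2E)-3,7,7-trimethyl-8-oxooct-2-enoate | CCOC(=O)/C=C(C)/CCCC(C)(C)C=O
F8 | step 5 | ethyl (2E,8E)-9-iodo-3,7,7-trimethylnona-2,8-dienoate | CCOC(=O)/C=C(C)/CCCC(C)(C)/C=C/I
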